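**Retrosynthetic overview**
1. Target ⇐ bis-silyl ether ⇐ ring-closing metathesis at C2=C3 (Z); the ten-membered carbocycle is closed last, between a vinyl epoxide and a dienyl vinyl group.
2. Key disconnection, C8–O: the sarracinate ester is attached with inversion to an (8S)-carbinol by a new deoxy-acyloxylation, which sets C8 and joins the side chain.
3. C7–C8: Barbier allylation of a β,γ-epoxy aldehyde with a 3-(bromomethyl)butenolide (gives the α-methylene lactone and C7).
4. Ring order: butenolide first (C6 by ProPhenol alkynylation of a Z-dienal, then hydroalumination/hydroxymethylation/lactonization), epoxide second (Shi epoxidation of a dienol from but-3-yn-1-ol), carbocycle third.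

Atom labels follow germacrane numbering: ring C1–C10, C1/C10 epoxide, C6 lactone carbinol, C8 ester carbinol, C11–C13 lactone carbons, C14 methyl, C15 CH2OH.
Assumption: (S,S)-ProPhenol is taken to deliver the alkynyl group to the Si face of aldehyde 5 (R carbinol); if the sense is opposite, the (R,R)-ligand is used.

**Step 1**
Reactants: 1 4,4-diethoxybut-2-yn-1-ol
Product: 3 (2E)-4,4-diethoxy-2-ethenylbut-2-en-1-ol, via cyclic alkenylmagnesium alkoxide 2 (not isolated)
Conditions: CH2=CHMgCl (3.5 equiv), THF, reflux, 16 h; sat. aq. NH4Cl, 0 °C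
Reagents that add atoms: vinylmagnesium chloride, C=C[Mg]Cl
Why: Alkoxide-directed anti-carbomagnesiation of a propargylic alcohol (Fallis–Duboudin reaction) puts vinyl on the carbon next to CH2O and magnesium on the other alkyne carbon from the opposite side, so protonolysis leaves the vinyl group cis to the acetal carbon (the later ring-cis C4=C5 geometry).

**Step 2**
Reactants: 3 (2E)-4,4-diethoxy-2-ethenylbut-2-en-1-ol
Product: 5 (2E)-3-({[tert-butyl(dimethyl)silyl]oxy}methyl)penta-2,4-dienal, via silyl ether acetal 4 (not isolated)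
Conditions: TBSCl, imidazole, CH2Cl2, 0 °C to rt; then SiO2, 10% aq. oxalic acid, CH2Cl2, rt
Reagents that add atoms: tert-butyl(chloro)dimethylsilane, CC(C)(C)[Si](C)(C)Cl; water, O
Why: Silyl protection followed by hydrolysis of the unsaturated acetal on wet silica with oxalic acid, conditions mild enough to keep the olefin geometry (formyl cis to vinyl) and the primary silyl ether.

**Step 3**
Reactants: 5 (2E)-3-({[tert-butyl(dimethyl)silyl]oxy}methyl)penta-2,4-dienal; 6 methyl prop-2-ynoate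
Product: 8 methyl (4R,5E)-6-({[tert-butyl(dimethyl)silyl]oxy}methyl)-4-hydroxyocta-5,7-dien-2-ynoate, via methylzinc acetylide 7 (not isolated)
Conditions: 6 (3 equiv), Me2Zn (3 equiv), (S,S)-ProPhenol (10 mol%), Ph3PO (20 mol%), toluene, 0 °C, 1 h; then 5, 4 °C, 24 h
Reagents that add atoms: none
Why: Trost ProPhenol dinuclear-zinc asymmetric alkynylation of an enal, in which the chiral dizinc pocket directs 1,2-addition of the alkynylzinc to one aldehyde face and sets C6 as R.

**Step 4**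
Reactants: 8 methyl (4R,5E)-6-({[tert-butyl(dimethyl)silyl]oxy}methyl)-4-hydroxyocta-5,7-dien-2-ynoate
Product: 11 (5R)-5-[(1E)-2-({[tert-butyl(dimethyl)silyl]oxy}methyl)buta-1,3-dien-1-yl]-3-(hydroxymethyl)furan-2(5H)-one, via vinylalane 9 (not isolated), via triene diol ester 10 (not isolated)
Conditions: iBu2AlH (2.2 equiv), HMPA (3 equiv), THF, 0 °C, 1 h; HCHO gas (cracked paraformaldehyde), −20 °C to rt; aq. potassium sodium tartrate, then 1 M citric acid
Reagents that add atoms: formaldehyde, C=O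
Why: Vinylalumination (HMPA-modified iBu2AlH adds hydride conjugately and syn to the ynoate) followed by hydroxymethylation with retention places the ester cis to the C6 oxygen, so the (Z)-γ-hydroxy enoate lactonizes to the butenolide without touching C6.

**Step 5**
Reactants: 11 (5R)-5-[(1E)-2-({[tert-butyl(dimethyl)silyl]oxy}methyl)buta-1,3-dien-1-yl]-3-(hydroxymethyl)furan-2(5H)-one
Product: 12 (5R)-3-(bromomethyl)-5-[(1E)-2-({[tert-butyl(dimethyl)silyl]oxy}methyl)buta-1,3-dien-1-yl]furan-2(5H)-one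
Conditions: CBr4, PPh3, CH2Cl2, 0 °C, 30 min
Reagents that add atoms: carbon tetrabromide, BrC(Br)(Br)Br
Why: Appel bromination of the primary allylic alcohol under neutral conditions, with no stereocentre involved.

**Step 6**
Reactants: 13 but-3-yn-1-ol
Product: 15 (3E)-3-methylhexa-3,5-dien-1-ol, via alkenylalane 14 (not isolated)
Conditions: Me3Al (3 equiv), Cp2ZrCl2 (0.25 equiv), CH2Cl2, 0 °C to rt, 12 h; then CH2=CHBr (2 equiv), Pd(PPh3)4 (3 mol%), ZnCl2 (0.2 equiv), THF, rt
Reagents that add atoms: trimethylaluminium, C[Al](C)C; vinyl bromide, C=CBr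
Why: Negishi zirconium-catalysed syn-carboalumination gives the (E)-alkenylalane, which is cross-coupled with retention (Negishi coupling) to the E-diene.

**Step 7**
Reactants: 15 (3E)-3-methylhexa-3,5-dien-1-ol
Product: 16 2-[(2R,3R)-3-ethenyl-2-methyloxiran-2-yl]ethan-1-ol
Conditions: D-fructose-derived Shi ketone (30 mol%), KHSO5 (as Oxone, 1.4 equiv), K2CO3, Bu4NHSO4 (5 mol%), MeCN–CH2(OMe)2–aq. Na2B4O7 buffer (pH 10.5), 0 °C
Reagents that add atoms: potassium peroxymonosulfate, [K+].[O-]S(=O)(=O)OO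
Why: Shi asymmetric epoxidation, in which the chiral dioxirane attacks the electron-richer trisubstituted olefin of the conjugated diene through a spiro transition state and sets C10 and C1 as R,R while the terminal vinyl group stays.

**Step 8**
Reactants: 16 2-[(2R,3R)-3-ethenyl-2-methyloxiran-2-yl]ethan-1-ol
Product: 17 2-[(2R,3R)-3-ethenyl-2-methyloxiran-2-yl]acetaldehyde
Conditions: Dess–Martin periodinane (1.2 equiv), NaHCO3, CH2Cl2, 0 °C, 30 min; used crude at once
Reagents that add atoms: none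
Why: Buffered Dess–Martin oxidation is neutral and fast enough to avoid β-elimination of the β,γ-epoxy aldehyde and leaves the stereocentres untouched.

**Step 9**
Reactants: 12 (5R)-3-(bromomethyl)-5-[(1E)-2-({[tert-butyl(dimethyl)silyl]oxy}methyl)buta-1,3-dien-1-yl]furan-2(5H)-one; 17 2-[(2R,3R)-3-ethenyl-2-methyloxiran-2-yl]acetaldehyde
Product: 19 (4R,5R)-5-[(1E)-2-({[tert-butyl(dimethyl)silyl]oxy}methyl)buta-1,3-dien-1-yl]-4-{(1S)-2-[(2R,3R)-3-ethenyl-2-methyloxiran-2-yl]-1-hydroxyethyl}-3-methylideneoxolan-2-one, via allylzinc bromide 18 (not isolated)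
Conditions: Zn dust (3 equiv), THF–sat. aq. NH4Cl (2:1), 0 °C, 1 h
Reagents that add atoms: none
Why: Barbier allylation with a 3-(bromomethyl)butenolide, where γ-attack through a Zimmerman–Traxler chair on the face opposite to the C6 substituent gives the trans-disubstituted α-methylene lactone (C7 R) and the ring-fixed E-type allylzinc gives the anti carbinol (C8 S, inverted in step 12).

**Step 10**
Reactants: 20 methyl but-2-ynoate
Product: 22 methyl (2Z)-2-(hydroxymethyl)but-2-enoate, via vinylalane 21 (not isolated)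
Conditions: iBu2AlH (1.1 equiv), HMPA (2 equiv), THF, 0 °C, 1 h; HCHO gas (cracked paraformaldehyde), −20 °C; aq. potassium sodium tartrate
Reagents that add atoms: formaldehyde, C=O
Why: Vinylalumination, in which syn hydroalumination and hydroxymethylation with retention give the Z ester (methyl cis to the ester group), the sarracinate geometry.

**Step 11**
Reactants: 22 methyl (2Z)-2-(hydroxymethyl)but-2-enoate
Product: 24 (2Z)-2-({[tert-butyl(dimethyl)silyl]oxy}methyl)but-2-enoic acid, via silyl ether ester 23 (not isolated)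
Conditions: TBSCl, imidazole, DMF, rt; then LiOH (2 equiv), THF–H2O, 0 °C to rt; 1 M HCl to pH 3
Reagents that add atoms: tert-butyl(chloro)dimethylsilane, CC(C)(C)[Si](C)(C)Cl; lithium hydroxide, [Li+].[OH-]
Why: Silylation and mild saponification of the methyl ester, with low temperature and short base contact to keep the Z double bond.

**Step 12**
Reactants: 19 (4R,5R)-5-[(1E)-2-({[tert-butyl(dimethyl)silyl]oxy}methyl)buta-1,3-dien-1-yl]-4-{(1S)-2-[(2R,3R)-3-ethenyl-2-methyloxiran-2-yl]-1-hydroxyethyl}-3-methylideneoxolan-2-one; 24 (2Z)-2-({[tert-butyl(dimethyl)silyl]oxy}methyl)but-2-enoic acid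
Product: 27 (1R)-1-{(2R,3R)-2-[(1E)-2-({[tert-butyl(dimethyl)silyl]oxy}methyl)buta-1,3-dien-1-yl]-4-methylidene-5-oxooxolan-3-yl}-2-[(2R,3R)-3-ethenyl-2-methyloxiran-2-yl]ethyl (2Z)-2-({[tert-butyl(dimethyl)silyl]oxy}methyl)but-2-enoate, via alkoxyimidazolium bifluoride 25 (not isolated), via trimethylsilyl ester 26 (not isolated)
Conditions: 19, PhenoFluor [1,3-bis(2,6-diisopropylphenyl)-2,2-difluoro-2,3-dihydro-1H-imidazole] (1.2 equiv), 1,4-dioxane, 0 to 23 °C, 30 min; then 26 [from 24 (2 equiv) and N-(trimethylsilyl)imidazole (3 equiv), dioxane, 23 °C], 23 to 45 °C, 6 h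
Reagents that add atoms: none
Why: Proposed new method: a deoxy-acyloxylation with inversion, in which PhenoFluor converts the C8 alcohol into the 2-alkoxyimidazolium bifluoride 25 (the activated intermediate of deoxyfluorination), the silyl ester 26 removes fluoride as Me3SiF and so releases the carboxylate as the only nucleophile in a tight ion pair, and the two 2,6-diisopropylphenyl groups block attack at the uronium carbon so that the carboxylate displaces the neutral urea at C8 by SN2 (8S to 8R) without any phosphine that could add to the methylene lactone; the closest known reaction types are PhenoFluor deoxyfluorination and PhenoFluor-mediated alkyl aryl ether formation from secondary alcohols with inversion, and O-alkylisourea esterification with inversion.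

**Step 13**
Reactants: 27 (1R)-1-{(2R,3R)-2-[(1E)-2-({[tert-butyl(dimethyl)silyl]oxy}methyl)buta-1,3-dien-1-yl]-4-methylidene-5-oxooxolan-3-yl}-2-[(2R,3R)-3-ethenyl-2-methyloxiran-2-yl]ethyl (2Z)-2-({[tert-butyl(dimethyl)silyl]oxy}methyl)but-2-enoate
Product: 28 (1R,6R,7R,8R,10R)-15-{[tert-butyl(dimethyl)silyl]oxy}-1,10-epoxy-8-{[(2Z)-2-({[tert-butyl(dimethyl)silyl]oxy}methyl)but-2-enoyl]oxy}germacra-2Z,4E,11(13)-trien-12,6-olide
Conditions: second-generation Hoveyda–Grubbs catalyst RuCl2(=CH-C6H4-2-OiPr)(H2IMes) (2 × 5 mol%), toluene, 0.5 mM, 60 °C, argon sparge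
Reagents that add atoms: none
Why: Ring-closing metathesis of the two monosubstituted vinyl groups, where the strained ten-membered ring can only hold the Z olefin at C2=C3 and the 1,1-disubstituted electron-poor methylene lactone and the trisubstituted olefins react far more slowly.

**Step 14**
Reactants: 28 (1R,6R,7R,8R,10R)-15-{[tert-butyl(dimethyl)silyl]oxy}-1,10-epoxy-8-{[(2Z)-2-({[tert-butyl(dimethyl)silyl]oxy}methyl)but-2-enoyl]oxy}germacra-2Z,4E,11(13)-trien-12,6-olide
Product: 29 (1R,6R,7R,8R,10R)-1,10-epoxy-15-hydroxy-8-{[(2Z)-2-(hydroxymethyl)but-2-enoyl]oxy}germacra-2Z,4E,11(13)-trien-12,6-olide (CNP0293319.2)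
Conditions: Bu4NF (4 equiv), AcOH (4 equiv), THF, 0 °C to rt
Reagents that add atoms: none
Why: Acetic acid-buffered fluoride desilylation removes both primary silyl ethers without opening the vinyl epoxide or adding to the methylene lactone, and no stereocentre changes.

**Compound list**
1 | 4,4-diethoxybut-2-yn-1-ol | CCOC(OCC)C#CCO | starting material
2 | 3-(diethoxymethyl)-4-ethenyl-2,5-dihydro-1,2-oxamagnesole | CCOC(OCC)C1=C(C=C)CO[Mg]1 | intermediate (not isolated)
3 | (2E)-4,4-diethoxy-2-ethenylbut-2-en-1-ol (vinyl cis to the acetal carbon) | CCOC(OCC)/C=C(CO)\C=C | intermediate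
4 | tert-butyl{[(2E)-4,4-diethoxy-2-ethenylbut-2-en-1-yl]oxy}dimethylsilane | CCOC(OCC)/C=C(CO[Si](C)(C)C(C)(C)C)\C=C | intermediate (not isolated)
5 | (2E)-3-({[tert-butyl(dimethyl)silyl]oxy}methyl)penta-2,4-dienal (formyl cis to vinyl) | O=C/C=C(CO[Si](C)(C)C(C)(C)C)\C=C | intermediate
6 | methyl prop-2-ynoate | C#CC(=O)OC | starting material
7 | methyl 3-(methylzincio)prop-2-ynoate | C[Zn]C#CC(=O)OC | intermediate (not isolated)
8 | methyl (4R,5E)-6-({[tert-butyl(dimethyl)silyl]oxy}methyl)-4-hydroxyocta-5,7-dien-2-ynoate | COC(=O)C#C[C@H](O)/C=C(CO[Si](C)(C)C(C)(C)C)\C=C | intermediate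
9 | methyl (2E,4R,5E)-2-(diisobutylalumanyl)-4-[(diisobutylalumanyl)oxy]-6-({[tert-butyl(dimethyl)silyl]oxy}methyl)octa-2,5,7-trienoate | COC(=O)/C(=C\[C@H](O[Al](CC(C)C)CC(C)C)/C=C(CO[Si](C)(C)C(C)(C)C)\C=C)[Al](CC(C)C)CC(C)C | intermediate (not isolated)
10 | methyl (2Z,4R,5E)-6-({[tert-butyl(dimethyl)silyl]oxy}methyl)-4-hydroxy-2-(hydroxymethyl)octa-2,5,7-trienoate | COC(=O)/C(CO)=C\[C@H](O)/C=C(CO[Si](C)(C)C(C)(C)C)\C=C | intermediate (not isolated)
11 | (5R)-5-[(1E)-2-({[tert-butyl(dimethyl)silyl]oxy}methyl)buta-1,3-dien-1-yl]-3-(hydroxymethyl)furan-2(5H)-one | O=C1O[C@H](/C=C(CO[Si](C)(C)C(C)(C)C)\C=C)C=C1CO | intermediate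
12 | (5R)-3-(bromomethyl)-5-[(1E)-2-({[tert-butyl(dimethyl)silyl]oxy}methyl)buta-1,3-dien-1-yl]furan-2(5H)-one | O=C1O[C@H](/C=C(CO[Si](C)(C)C(C)(C)C)\C=C)C=C1CBr | intermediate
13 | but-3-yn-1-ol | C#CCCO | starting material
14 | dimethyl{(1E)-4-[(dimethylalumanyl)oxy]-2-methylbut-1-en-1-yl}alumane | C/C(CCO[Al](C)C)=C\[Al](C)C | intermediate (not isolated)
15 | (3E)-3-methylhexa-3,5-dien-1-ol | OCC/C(C)=C/C=C | intermediate
16 | 2-[(2R,3R)-3-ethenyl-2-methyloxiran-2-yl]ethan-1-ol | OCC[C@@]1(C)O[C@@H]1C=C | intermediate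
17 | 2-[(2R,3R)-3-ethenyl-2-methyloxiran-2-yl]acetaldehyde | O=CC[C@@]1(C)O[C@@H]1C=C | intermediate
18 | bromo({(5R)-5-[(1E)-2-({[tert-butyl(dimethyl)silyl]oxy}methyl)buta-1,3-dien-1-yl]-2-oxo-2,5-dihydrofuran-3-yl}methyl)zinc | O=C1O[C@H](/C=C(CO[Si](C)(C)C(C)(C)C)\C=C)C=C1C[Zn]Br | intermediate (not isolated)
19 | (4R,5R)-5-[(1E)-2-({[tert-butyl(dimethyl)silyl]oxy}methyl)buta-1,3-dien-1-yl]-4-{(1S)-2-[(2R,3R)-3-ethenyl-2-methyloxiran-2-yl]-1-hydroxyethyl}-3-methylideneoxolan-2-one | C=C1C(=O)O[C@H](/C=C(CO[Si](C)(C)C(C)(C)C)\C=C)[C@H]1[C@@H](O)C[C@@]1(C)O[C@@H]1C=C | intermediate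
20 | methyl but-2-ynoate | CC#CC(=O)OC | starting material
21 | methyl (2E)-2-(diisobutylalumanyl)but-2-enoate | COC(=O)/C(=C\C)[Al](CC(C)C)CC(C)C | intermediate (not isolated)
22 | methyl (2Z)-2-(hydroxymethyl)but-2-enoate | COC(=O)/C(=C\C)CO | intermediate
23 | methyl (2Z)-2-({[tert-butyl(dimethyl)silyl]oxy}methyl)but-2-enoate | COC(=O)/C(=C\C)CO[Si](C)(C)C(C)(C)C | intermediate (not isolated)
24 | (2Z)-2-({[tert-butyl(dimethyl)silyl]oxy}methyl)but-2-enoic acid | OC(=O)/C(=C\C)CO[Si](C)(C)C(C)(C)C | intermediate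
25 | 1,3-bis(2,6-diisopropylphenyl)-2-{[(1S)-1-{(2R,3R)-2-[(1E)-2-({[tert-butyl(dimethyl)silyl]oxy}methyl)buta-1,3-dien-1-yl]-4-methylidene-5-oxooxolan-3-yl}-2-[(2R,3R)-3-ethenyl-2-methyloxiran-2-yl]ethyl]oxy}imidazol-1-ium hydrogen difluoride | C=C1C(=O)O[C@H](/C=C(CO[Si](C)(C)C(C)(C)C)\C=C)[C@H]1[C@@H](Oc1n(-c2c(C(C)C)cccc2C(C)C)cc[n+]1-c1c(C(C)C)cccc1C(C)C)C[C@@]1(C)O[C@@H]1C=C.F.[F-] | intermediate (not isolated)
26 | trimethylsilyl (2Z)-2-({[tert-butyl(dimethyl)silyl]oxy}methyl)but-2-enoate | C[Si](C)(C)OC(=O)/C(=C\C)CO[Si](C)(C)C(C)(C)C | intermediate (not isolated)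
27 | (1R)-1-{(2R,3R)-2-[(1E)-2-({[tert-butyl(dimethyl)silyl]oxy}methyl)buta-1,3-dien-1-yl]-4-methylidene-5-oxooxolan-3-yl}-2-[(2R,3R)-3-ethenyl-2-methyloxiran-2-yl]ethyl (2Z)-2-({[tert-butyl(dimethyl)silyl]oxy}methyl)but-2-enoate | C=C1C(=O)O[C@H](/C=C(CO[Si](C)(C)C(C)(C)C)\C=C)[C@H]1[C@H](OC(=O)/C(=C\C)CO[Si](C)(C)C(C)(C)C)C[C@@]1(C)O[C@@H]1C=C | intermediate
28 | (1R,6R,7R,8R,10R)-15-{[tert-butyl(dimethyl)silyl]oxy}-1,10-epoxy-8-{[(2Z)-2-({[tert-butyl(dimethyl)silyl]oxy}methyl)but-2-enoyl]oxy}germacra-2Z,4E,11(13)-trien-12,6-olide (both ring olefins cis in the ring) | C=C1C(=O)O[C@@H]2/C=C(CO[Si](C)(C)C(C)(C)C)\C=C/[C@H]3O[C@]3(C)C[C@@H](OC(=O)/C(=C\C)CO[Si](C)(C)C(C)(C)C)[C@@H]12 | intermediate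
29 | (1R,6R,7R,8R,10R)-1,10-epoxy-15-hydroxy-8-{[(2Z)-2-(hydroxymethyl)but-2-enoyl]oxy}germacra-2Z,4E,11(13)-trien-12,6-olide (CNP0293319.2) | C=C1C(=O)O[C@@H]2/C=C(CO)\C=C/[C@H]3O[C@]3(C)C[C@@H](OC(=O)/C(=C\C)CO)[C@@H]12 | target

**Step count**
Total: 14 steps. Longest linear sequence: 9 steps (steps 1–5, 9, 12, 13, 14).

**Three steps most likely to fail**

Step 12 (the proposed new deoxy-acyloxylation). It can fail by E2 loss toward C7, by acyl transfer with retention, or by C–F formation. The fallback uses known chemistry and separates inversion from acylation. It sets out from 19: a Mitsunobu reaction with formic acid (PPh3, DIAD, toluene, 0 °C, betaine pre-formed) gives the inverted C8 formate F1. Brief treatment with KHCO3 in MeOH–H2O at 0 °C gives the 8R alcohol F2. Yamaguchi esterification of F2 with acid 24 (2,4,6-trichlorobenzoyl chloride, Et3N, toluene, then catalytic DMAP, rt) goes with retention and comes back to the route at 27.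

Step 13 (ring-closing metathesis). It can fail through ring strain and oligomers, or through competing closure of a ruthenium carbene onto the methylene lactone to give a six- or seven-membered ring. The fallback masks the methylene group and sets out from 27: Me2NH (2 M in THF, 0 °C) adds to the methylene lactone to give the dimethylaminomethyl lactone F3. F3, as its camphorsulfonate salt, is cyclized with the same ruthenium catalyst to the macrocyclic amine F4. MeI in MeCN gives the methiodide F5, which loses trimethylamine with aq. NaHCO3 and comes back to the route at 28.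

Step 1 (uncatalysed carbomagnesiation next to an acetal). At reflux the alkenylmagnesium intermediate may lose ethoxide to give an allene, or the addition may stall. The fallback sets out from 1: hydroxyl-directed trans-hydrostannation ([Cp*RuCl]4 (1 mol%), Bu3SnH, CH2Cl2, rt) gives the alkenylstannane F6 with tin cis to the acetal carbon. Stille coupling of F6 with vinyl bromide (Pd(PPh3)4, CuI, DMF, 40 °C) comes back to the route at 3.

**Further compounds**
F1 | step 12 | (1R)-1-{(2R,3R)-2-[(1E)-2-({[tert-butyl(dimethyl)silyl]oxy}methyl)buta-1,3-dien-1-yl]-4-methylidene-5-oxooxolan-3-yl}-2-[(2R,3R)-3-ethenyl-2-methyloxiran-2-yl]ethyl formate | C=C1C(=O)O[C@H](/C=C(CO[Si](C)(C)C(C)(C)C)\C=C)[C@H]1[C@H](OC=O)C[C@@]1(C)O[C@@H]1C=C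
F2 | step 12 | (4R,5R)-5-[(1E)-2-({[tert-butyl(dimethyl)silyl]oxy}methyl)buta-1,3-dien-1-yl]-4-{(1R)-2-[(2R,3R)-3-ethenyl-2-methyloxiran-2-yl]-1-hydroxyethyl}-3-methylideneoxolan-2-one | C=C1C(=O)O[C@H](/C=C(CO[Si](C)(C)C(C)(C)C)\C=C)[C@H]1[C@H](O)C[C@@]1(C)O[C@@H]1C=C
F3 | step 13 | dimethylamine adduct of 27 at the lactone methylene (3-[(dimethylamino)methyl]oxolan-2-one, C11 configuration not defined) | CN(C)CC1C(=O)O[C@H](/C=C(CO[Si](C)(C)C(C)(C)C)\C=C)[C@H]1[C@H](OC(=O)/C(=C\C)CO[Si](C)(C)C(C)(C)C)C[C@@]1(C)O[C@@H]1C=C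
F4 | step 13 | 13-(dimethylamino)-11,13-dihydro derivative of macrocycle 28 | CN(C)CC1C(=O)O[C@@H]2/C=C(CO[Si](C)(C)C(C)(C)C)\C=C/[C@H]3O[C@]3(C)C[C@@H](OC(=O)/C(=C\C)CO[Si](C)(C)C(C)(C)C)[C@@H]12
F5 | step 13 | 13-(trimethylammonio)-11,13-dihydro derivative of macrocycle 28, iodide | C[N+](C)(C)CC1C(=O)O[C@@H]2/C=C(CO[Si](C)(C)C(C)(C)C)\C=C/[C@H]3O[C@]3(C)C[C@@H](OC(=O)/C(=C\C)CO[Si](C)(C)C(C)(C)C)[C@@H]12.[I-]
F6 | step 1 | (2Z)-4,4-diethoxy-2-(tributylstannyl)but-2-en-1-ol | CCOC(OCC)/C=C(CO)\[Sn](CCCC)(CCCC)CCCC
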